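**Plan**
- Retrosynthesis: the C4–C4a acyl–arene bond of ring C is cut first, then the O1–C2 benzylic aryl ether, then C8–CH2 (prenyl) and C6–CH2 (hydroxyethyl) on ring A, and C2–C3 in the three-carbon chain.
- Enabling feature: ring A is a 2-(2-hydroxyethyl)phloroglucinol with a mirror plane through C6 and C8a–O1. O1 is the one oxygen para to C6, and C8 and C4a are equivalent, so once one of them carries the prenyl group the other is the only free ring carbon and has to become C4a.
- Forward: ring A is dressed on phloroglucinol (ortho-lithiation/ethylene oxide at C6, O-tert-prenylation/Claisen shift to C8), the B-ring carbinol is built from vanillin, the halves are joined at O1–C2, and ring C, the only ring formed, is closed last by acylation before global deprotection.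
- Stereochemistry: C2 is the only stereocentre. An (R)-carbinol from Ru-catalysed asymmetric transfer hydrogenation is inverted to (S) in a Mitsunobu etherification and is a spectator afterwards.

Key step: step 15

Target: laxiflorin, (2S)-5,7-dihydroxy-2-(4-hydroxy-3-methoxyphenyl)-6-(2-hydroxyethyl)-8-(3-methylbut-2-enyl)chroman-4-one.
Assumption: the sense of the transfer hydrogenation in step 12 is taken from the aryl methyl ketone series ((R,R)-ligand gives the (R)-carbinol); if the β-keto ester behaved oppositely, the (S,S)-ligand would be used.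

**Route**

Step 1
Reactants: 1 phloroglucinol
Product: 2 3,5-bis(methoxymethoxy)phenol
Conditions: MOMCl (2.0 equiv), i-Pr2NEt, DMF, 0 °C → rt; chromatography
Reagents that add atoms: chloromethyl methyl ether (MOMCl), COCCl
Why: Williamson-type O-alkylation of the C3-symmetric triphenol is statistical but constitutionally unambiguous, because any two of the three equivalent hydroxyls give the same bis-ether, which should separate from the mono- and tris-ethers by polarity.

Step 2
Reactants: 2 3,5-bis(methoxymethoxy)phenol
Product: 3 1-(benzyloxy)-3,5-bis(methoxymethoxy)benzene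
Conditions: BnBr, K2CO3, DMF, rt
Reagents that add atoms: benzyl bromide, BrCc1ccccc1
Why: Williamson etherification of the one remaining phenol marks the future O1 with a benzyl group that is orthogonal to MOM and silyl ethers and can be removed by hydrogenolysis while no alkene is yet present.

Step 3
Reactants: 3 1-(benzyloxy)-3,5-bis(methoxymethoxy)benzene; 4 ethylene oxide
Product: 6 2-[4-(benzyloxy)-2,6-bis(methoxymethoxy)phenyl]ethan-1-ol, via aryllithium 5 (not isolated)
Conditions: n-BuLi, THF, 0 °C; then 4 (solution in THF), −78 °C → rt; H2O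
Reagents that add atoms: none
Why: Directed ortho-metalation should take place at the carbon flanked by both MOM ethers, which cooperate as the strongest directing groups while the benzyl ether is a much weaker director, and the aryllithium then opens the epoxide by SN2 to install the two-carbon alcohol at the future C6.

Step 4
Reactants: 6 2-[4-(benzyloxy)-2,6-bis(methoxymethoxy)phenyl]ethan-1-ol
Product: 7 {2-[4-(benzyloxy)-2,6-bis(methoxymethoxy)phenyl]ethoxy}(tert-butyl)dimethylsilane
Conditions: TBSCl, imidazole, DMF, rt
Reagents that add atoms: tert-butyldimethylsilyl chloride (TBSCl), CC(C)(C)[Si](C)(C)Cl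
Why: Standard silylation of a primary alcohol masks it against the later Mitsunobu and acylation steps.

Step 5
Reactants: 7 {2-[4-(benzyloxy)-2,6-bis(methoxymethoxy)phenyl]ethoxy}(tert-butyl)dimethylsilane
Product: 8 4-[2-(tert-butyldimethylsilyloxy)ethyl]-3,5-bis(methoxymethoxy)phenol
Conditions: H2 (1 atm), 10% Pd/C, EtOAc, rt
Reagents that add atoms: none
Why: Catalytic hydrogenolysis should cleave the aryl benzyl ether selectively, MOM and TBS ethers being inert in a non-protic solvent, and it frees the oxygen para to the side chain with both ortho carbons still equivalent.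

Step 6
Reactants: 9 2-methylbut-3-en-2-ol
Product: 11 tert-butyl 2-methylbut-3-en-2-yl carbonate, via lithium alkoxide 10 (not isolated)
Conditions: n-BuLi, THF, −78 → 0 °C; Boc2O, 0 °C → rt
Reagents that add atoms: di-tert-butyl dicarbonate (Boc2O), CC(C)(C)OC(=O)OC(=O)OC(C)(C)C
Why: O-Acylation of the lithium tertiary alkoxide with Boc2O is the usual way to this mixed carbonate, the ionisable partner for the palladium-catalysed allylic etherification.

Step 7
Reactants: 8 4-[2-(tert-butyldimethylsilyloxy)ethyl]-3,5-bis(methoxymethoxy)phenol; 11 tert-butyl 2-methylbut-3-en-2-yl carbonate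
Product: 12 tert-butyl{2-[2,6-bis(methoxymethoxy)-4-(2-methylbut-3-en-2-yloxy)phenyl]ethoxy}dimethylsilane
Conditions: Pd(PPh3)4 (3 mol %), THF, 0 °C
Reagents that add atoms: none
Why: In this Tsuji–Trost O-allylation the carbonate ionises to a 1,1-dimethyl-π-allylpalladium tert-butoxide that deprotonates the unhindered phenol, and the phenoxide should attack the more substituted allyl terminus under kinetic control at low temperature to give the reverse-prenyl ether.

Step 8
Reactants: 12 tert-butyl{2-[2,6-bis(methoxymethoxy)-4-(2-methylbut-3-en-2-yloxy)phenyl]ethoxy}dimethylsilane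
Product: 14 4-[2-(tert-butyldimethylsilyloxy)ethyl]-3,5-bis(methoxymethoxy)-2-(3-methylbut-2-en-1-yl)phenol, via ortho-dienone 13 (not isolated)
Conditions: o-xylene, 140 °C
Reagents that add atoms: none
Why: The aromatic Claisen rearrangement ([3,3]) moves the allyl unit with transposition to an ortho carbon, so the 1,1-dimethylallyl ether becomes a linear prenyl group after tautomerisation of the dienone, and one product is expected because the two ortho carbons are equivalent and the para carbon is blocked.

Step 9
Reactants: 15 vanillin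
Product: 16 4-formyl-2-methoxyphenyl acetate (vanillin acetate)
Conditions: Ac2O, pyridine, rt
Reagents that add atoms: acetic anhydride, CC(=O)OC(C)=O
Why: Acetylation of the phenol gives the aryl acetate that lowers the donor strength of the 4'-oxygen for the later substitution and acylation steps.

Step 10
Reactants: 16 4-formyl-2-methoxyphenyl acetate; 17 allyl acetate
Product: 19 allyl (±)-3-(4-acetoxy-3-methoxyphenyl)-3-hydroxypropanoate, via lithium enolate 18 (not isolated)
Conditions: LDA, 17, THF, −78 °C; then 16, −78 °C; AcOH quench at −78 °C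
Reagents that add atoms: none
Why: Aldol addition of the preformed lithium ester enolate to the aldehyde at −78 °C is much faster than attack on the aryl acetate and forms the C2–C3 bond, the racemic carbinol being erased in the next step.

Step 11
Reactants: 19 allyl (±)-3-(4-acetoxy-3-methoxyphenyl)-3-hydroxypropanoate
Product: 20 allyl 3-(4-acetoxy-3-methoxyphenyl)-3-oxopropanoate
Conditions: Dess–Martin periodinane, CH2Cl2, 0 °C → rt
Reagents that add atoms: none
Why: Dess–Martin oxidation of the benzylic secondary alcohol should give the β-keto ester under non-basic conditions that leave the allyl ester and the aryl acetate alone.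

Step 12
Reactants: 20 allyl 3-(4-acetoxy-3-methoxyphenyl)-3-oxopropanoate
Product: 21 allyl (R)-3-(4-acetoxy-3-methoxyphenyl)-3-hydroxypropanoate
Conditions: RuCl[(R,R)-TsDPEN](p-cymene) (1 mol %), HCO2H/Et3N (5:2), DMF, rt
Reagents that add atoms: none
Why: Noyori–Ikariya asymmetric transfer hydrogenation reduces aryl β-keto esters chemoselectively at C=O through a six-membered hydride/proton transfer in which the CH/π contact between arene ligand and aryl ketone fixes the face, so the (R,R)-ligand is expected to give the (R)-carbinol without touching the allyl C=C.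

Step 13
Reactants: 14 4-[2-(tert-butyldimethylsilyloxy)ethyl]-3,5-bis(methoxymethoxy)-2-(3-methylbut-2-en-1-yl)phenol; 21 allyl (R)-3-(4-acetoxy-3-methoxyphenyl)-3-hydroxypropanoate
Product: 22 allyl (S)-3-(4-acetoxy-3-methoxyphenyl)-3-{3,5-bis(methoxymethoxy)-4-[2-(tert-butyldimethylsilyloxy)ethyl]-2-(3-methylbut-2-en-1-yl)phenoxy}propanoate
Conditions: PPh3, DIAD, toluene, 0 °C → rt
Reagents that add atoms: none
Why: In the Mitsunobu etherification the phenoxide displaces the alkoxyphosphonium group by SN2 with inversion, turning the (R)-carbinol into the (S)-benzylic aryl ether, while the 4-acetoxy group disfavours an SN1 pathway and a non-polar solvent at low temperature limits β-elimination to the cinnamate.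

Step 14
Reactants: 22 allyl (S)-3-(4-acetoxy-3-methoxyphenyl)-3-{3,5-bis(methoxymethoxy)-4-[2-(tert-butyldimethylsilyloxy)ethyl]-2-(3-methylbut-2-en-1-yl)phenoxy}propanoate
Product: 23 (S)-3-(4-acetoxy-3-methoxyphenyl)-3-{3,5-bis(methoxymethoxy)-4-[2-(tert-butyldimethylsilyloxy)ethyl]-2-(3-methylbut-2-en-1-yl)phenoxy}propanoic acid
Conditions: Pd(PPh3)4 (5 mol %), N-methylaniline, THF, rt; pH 4 buffer work-up
Reagents that add atoms: none
Why: Palladium(0)-catalysed deallylation with π-allyl transfer to a weakly nucleophilic aniline frees the acid under near-neutral conditions, avoiding both the E1cB loss of aryloxide that saponification would risk and the aminolysis of the aryl acetate that a more nucleophilic amine scavenger would cause.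

Step 15
Reactants: 23 (S)-3-(4-acetoxy-3-methoxyphenyl)-3-{3,5-bis(methoxymethoxy)-4-[2-(tert-butyldimethylsilyloxy)ethyl]-2-(3-methylbut-2-en-1-yl)phenoxy}propanoic acid
Product: 25 (2S)-4'-O-acetyl-5,7-bis-O-(methoxymethyl)-O-(tert-butyldimethylsilyl)laxiflorin, via mixed anhydride 24 (not isolated)
Conditions: (CF3CO)2O (1.5 equiv), CH2Cl2, 0 °C; cold aq. NaHCO3
Reagents that add atoms: none
Why: TFAA converts the acid into mixed anhydride 24, whose acylium-like C4 is attacked by C4a, and the arenium ion then loses its proton to trifluoroacetate (intramolecular Friedel–Crafts acylation, SEAr). The closest known reaction type is the TFAA- or polyphosphoric-acid-promoted cyclisation of 3-aryloxypropanoic acids to chroman-4-ones and of 3-aryl-3-aryloxypropanoic acids to flavanones. Ring C closes in a 6-exo-trig mode at the acyl carbon, the carbonyl oxygen staying outside the new ring. No stereocentre is created; C2 is a spectator whose benzylic C2–O1 bond is kept from ionising by the weakly donating 4'-acetoxy group and by the 3'-methoxy group being meta to C2. Site selectivity needs no control because C4a, ortho to O1 and O5 and para to O7, is the only unsubstituted carbon of ring A, and it is far more nucleophilic than C6' of ring B, so indanone formation should not compete. The chemoselectivity that is needed, acylation before acidolysis of the O5 MOM ether, rests on the high nucleophilicity of this carbon at 0 °C and short contact with the trifluoroacetic acid that is released; loss of a MOM or silyl group after closure is harmless since step 16 removes them all.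

Step 16
Reactants: 25 (2S)-4'-O-acetyl-5,7-bis-O-(methoxymethyl)-O-(tert-butyldimethylsilyl)laxiflorin
Product: 26 laxiflorin
Conditions: HCl (1.25 M in MeOH), 0 → 35 °C
Reagents that add atoms: none
Why: Acid-catalysed methanolysis (acetal exchange, desilylation and transesterification) should remove both MOM ethers, the primary silyl ether and the aryl acetate in one operation, and acid is chosen because flavanones lose their C2 configuration by ring opening under base but not under mild acid at or near room temperature.

**Compound list**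
1 | phloroglucinol | Oc1cc(O)cc(O)c1 | starting material
2 | 3,5-bis(methoxymethoxy)phenol | COCOc1cc(O)cc(OCOC)c1 | intermediate
3 | 1-(benzyloxy)-3,5-bis(methoxymethoxy)benzene | COCOc1cc(OCc2ccccc2)cc(OCOC)c1 | intermediate
4 | ethylene oxide | C1CO1 | starting material
5 | [4-(benzyloxy)-2,6-bis(methoxymethoxy)phenyl]lithium | [Li]c1c(OCOC)cc(OCc2ccccc2)cc1OCOC | intermediate
6 | 2-[4-(benzyloxy)-2,6-bis(methoxymethoxy)phenyl]ethan-1-ol | COCOc1cc(OCc2ccccc2)cc(OCOC)c1CCO | intermediate
7 | {2-[4-(benzyloxy)-2,6-bis(methoxymethoxy)phenyl]ethoxy}(tert-butyl)dimethylsilane | COCOc1cc(OCc2ccccc2)cc(OCOC)c1CCO[Si](C)(C)C(C)(C)C | intermediate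
8 | 4-[2-(tert-butyldimethylsilyloxy)ethyl]-3,5-bis(methoxymethoxy)phenol | COCOc1cc(O)cc(OCOC)c1CCO[Si](C)(C)C(C)(C)C | intermediate
9 | 2-methylbut-3-en-2-ol | C=CC(C)(C)O | starting material
10 | lithium 2-methylbut-3-en-2-olate | C=CC(C)(C)O[Li] | intermediate
11 | tert-butyl 2-methylbut-3-en-2-yl carbonate | C=CC(C)(C)OC(=O)OC(C)(C)C | intermediate
12 | tert-butyl{2-[2,6-bis(methoxymethoxy)-4-(2-methylbut-3-en-2-yloxy)phenyl]ethoxy}dimethylsilane (aryl 1,1-dimethylallyl ether) | COCOc1cc(OC(C)(C)C=C)cc(OCOC)c1CCO[Si](C)(C)C(C)(C)C | intermediate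
13 | 4-[2-(tert-butyldimethylsilyloxy)ethyl]-3,5-bis(methoxymethoxy)-6-(3-methylbut-2-en-1-yl)cyclohexa-2,4-dien-1-one (racemic at C6) | O=C1C=C(OCOC)C(CCO[Si](C)(C)C(C)(C)C)=C(OCOC)C1CC=C(C)C | intermediate
14 | 4-[2-(tert-butyldimethylsilyloxy)ethyl]-3,5-bis(methoxymethoxy)-2-(3-methylbut-2-en-1-yl)phenol | Oc1cc(OCOC)c(CCO[Si](C)(C)C(C)(C)C)c(OCOC)c1CC=C(C)C | intermediate
15 | vanillin | COc1cc(C=O)ccc1O | starting material
16 | 4-formyl-2-methoxyphenyl acetate | COc1cc(C=O)ccc1OC(C)=O | intermediate
17 | allyl acetate | CC(=O)OCC=C | starting material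
18 | lithium enolate of allyl acetate | C=C(O[Li])OCC=C | intermediate
19 | allyl (±)-3-(4-acetoxy-3-methoxyphenyl)-3-hydroxypropanoate | COc1cc(C(O)CC(=O)OCC=C)ccc1OC(C)=O | intermediate
20 | allyl 3-(4-acetoxy-3-methoxyphenyl)-3-oxopropanoate | COc1cc(C(=O)CC(=O)OCC=C)ccc1OC(C)=O | intermediate
21 | allyl (R)-3-(4-acetoxy-3-methoxyphenyl)-3-hydroxypropanoate | COc1cc([C@H](O)CC(=O)OCC=C)ccc1OC(C)=O | intermediate
22 | allyl (S)-3-(4-acetoxy-3-methoxyphenyl)-3-{3,5-bis(methoxymethoxy)-4-[2-(tert-butyldimethylsilyloxy)ethyl]-2-(3-methylbut-2-en-1-yl)phenoxy}propanoate | COc1cc([C@@H](Oc2cc(OCOC)c(CCO[Si](C)(C)C(C)(C)C)c(OCOC)c2CC=C(C)C)CC(=O)OCC=C)ccc1OC(C)=O | intermediate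
23 | (S)-3-(4-acetoxy-3-methoxyphenyl)-3-{3,5-bis(methoxymethoxy)-4-[2-(tert-butyldimethylsilyloxy)ethyl]-2-(3-methylbut-2-en-1-yl)phenoxy}propanoic acid | COc1cc([C@@H](Oc2cc(OCOC)c(CCO[Si](C)(C)C(C)(C)C)c(OCOC)c2CC=C(C)C)CC(=O)O)ccc1OC(C)=O | intermediate
24 | mixed anhydride of 23 with trifluoroacetic acid, (S)-configured | COc1cc([C@@H](Oc2cc(OCOC)c(CCO[Si](C)(C)C(C)(C)C)c(OCOC)c2CC=C(C)C)CC(=O)OC(=O)C(F)(F)F)ccc1OC(C)=O | intermediate
25 | (2S)-4'-O-acetyl-5,7-bis-O-(methoxymethyl)-O-(tert-butyldimethylsilyl)laxiflorin | COc1cc([C@@H]2CC(=O)c3c(OCOC)c(CCO[Si](C)(C)C(C)(C)C)c(OCOC)c(CC=C(C)C)c3O2)ccc1OC(C)=O | intermediate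
26 | laxiflorin, (2S)-5,7-dihydroxy-2-(4-hydroxy-3-methoxyphenyl)-6-(2-hydroxyethyl)-8-(3-methylbut-2-en-1-yl)chroman-4-one | COc1cc([C@@H]2CC(=O)c3c(O)c(CCO)c(O)c(CC=C(C)C)c3O2)ccc1O | target

**Step count**
Total: 16 steps. Longest linear sequence: 11 steps (1–5, 7, 8, 13–16, from phloroglucinol).

**Steps most likely to fail**

Step 13 (Mitsunobu etherification). β-Elimination of the activated carbinol to the cinnamate may outrun substitution by the ortho-substituted, weakly acidic phenol, and partial ionisation at the benzylic carbon may erode the configuration. The fallback sets out from 21, uses phenol 14 and rejoins the route at 23. It moves the carbinol partner to the alcohol oxidation level, where no acidic α-hydrogen remains. Deallylation of 21 with Pd(PPh3)4 and N-methylaniline should give (R)-3-(4-acetoxy-3-methoxyphenyl)-3-hydroxypropanoic acid F1. Borane–dimethyl sulfide in THF at 0 °C, which reduces a carboxylic acid much faster than an aryl ester, should give 4-[(1R)-1,3-dihydroxypropyl]-2-methoxyphenyl acetate F2. TESCl and imidazole at −40 °C should silylate the primary hydroxyl only, giving 4-[(1R)-1-hydroxy-3-(triethylsilyloxy)propyl]-2-methoxyphenyl acetate F3. Mitsunobu coupling of F3 with 14 (PPh3, DIAD, toluene), the reaction type well established for 1-aryl-3-substituted propan-1-ols and ortho-substituted phenols, should give with inversion the (S)-configured aryl ether 4-[(1S)-1-{3,5-bis(methoxymethoxy)-4-[2-(tert-butyldimethylsilyloxy)ethyl]-2-(3-methylbut-2-en-1-yl)phenoxy}-3-(triethylsilyloxy)propyl]-2-methoxyphenyl acetate F4. PPTS in methanol at 0 °C should remove the triethylsilyl group in the presence of the TBS ether to give the corresponding (S)-3-hydroxypropyl ether F5. TEMPO with PhI(OAc)2 in aqueous acetonitrile should then oxidise the primary alcohol to acid 23.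

Step 15 (ring closure). The trifluoroacetic acid released may cleave the O5 MOM ether before the ring closes, after which the phenol is trifluoroacetylated and the ring deactivated; intermolecular trifluoroacetylation of C4a by excess anhydride is a second possibility. The fallback sets out from 23 and rejoins at 25. It separates activation from ring closure so that no free Brønsted acid is present. 1-Chloro-N,N,2-trimethylprop-1-en-1-amine in CH2Cl2 at 0 °C should convert 23 under neutral conditions into the (S)-acid chloride F6. Chloride abstraction with silver triflate in the presence of 2,6-di-tert-butyl-4-methylpyridine at −78 → −20 °C should release the acyl triflate, a known Friedel–Crafts acylating species, and the hindered base takes up the triflic acid as 25 forms.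

Step 16 (global deprotection). The exposure to acid needed for methanolysis of the aryl acetate may allow Markovnikov addition of the C7 hydroxyl or of methanol to the prenyl double bond, and some loss of C2 configuration on prolonged warming. The fallback sets out from 25 and rejoins at 26. It removes the three kinds of protecting group one after another without protic acid or base. Lipase-catalysed alcoholysis (immobilised Candida antarctica lipase B, n-butanol, MTBE, 40 °C), a known neutral way to cleave phenolic acetates of flavonoids, should give (2S)-5,7-bis-O-(methoxymethyl)-O-(tert-butyldimethylsilyl)laxiflorin F7. Zinc bromide with propane-1-thiol in CH2Cl2 at 0 °C should cleave both MOM ethers within minutes to give (2S)-O-(tert-butyldimethylsilyl)laxiflorin F8. HF·pyridine in THF at 0 °C should then remove the silyl ether to give 26.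

**Further compounds**
F1 | step 13 | (R)-3-(4-acetoxy-3-methoxyphenyl)-3-hydroxypropanoic acid | COc1cc([C@H](O)CC(=O)O)ccc1OC(C)=O
F2 | step 13 | 4-[(1R)-1,3-dihydroxypropyl]-2-methoxyphenyl acetate | COc1cc([C@H](O)CCO)ccc1OC(C)=O
F3 | step 13 | 4-[(1R)-1-hydroxy-3-(triethylsilyloxy)propyl]-2-methoxyphenyl acetate | COc1cc([C@H](O)CCO[Si](CC)(CC)CC)ccc1OC(C)=O
F4 | step 13 | 4-[(1S)-1-{3,5-bis(methoxymethoxy)-4-[2-(tert-butyldimethylsilyloxy)ethyl]-2-(3-methylbut-2-en-1-yl)phenoxy}-3-(triethylsilyloxy)propyl]-2-methoxyphenyl acetate | COc1cc([C@@H](Oc2cc(OCOC)c(CCO[Si](C)(C)C(C)(C)C)c(OCOC)c2CC=C(C)C)CCO[Si](CC)(CC)CC)ccc1OC(C)=O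
F5 | step 13 | 4-[(1S)-1-{3,5-bis(methoxymethoxy)-4-[2-(tert-butyldimethylsilyloxy)ethyl]-2-(3-methylbut-2-en-1-yl)phenoxy}-3-hydroxypropyl]-2-methoxyphenyl acetate | COc1cc([C@@H](Oc2cc(OCOC)c(CCO[Si](C)(C)C(C)(C)C)c(OCOC)c2CC=C(C)C)CCO)ccc1OC(C)=O
F6 | step 15 | (S)-3-(4-acetoxy-3-methoxyphenyl)-3-{3,5-bis(methoxymethoxy)-4-[2-(tert-butyldimethylsilyloxy)ethyl]-2-(3-methylbut-2-en-1-yl)phenoxy}propanoyl chloride | COc1cc([C@@H](Oc2cc(OCOC)c(CCO[Si](C)(C)C(C)(C)C)c(OCOC)c2CC=C(C)C)CC(=O)Cl)ccc1OC(C)=O
F7 | step 16 | (2S)-5,7-bis-O-(methoxymethyl)-O-(tert-butyldimethylsilyl)laxiflorin | COc1cc([C@@H]2CC(=O)c3c(OCOC)c(CCO[Si](C)(C)C(C)(C)C)c(OCOC)c(CC=C(C)C)c3O2)ccc1O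
F8 | step 16 | (2S)-O-(tert-butyldimethylsilyl)laxiflorin | COc1cc([C@@H]2CC(=O)c3c(O)c(CCO[Si](C)(C)C(C)(C)C)c(O)c(CC=C(C)C)c3O2)ccc1O
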